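**Retrosynthetic overview**
1. The target is traced back, through acetylation, desilylation and adjustment of C14 from ester to aldehyde, to a bis-silylated tert-butyl glycidate that already holds the whole 11-oxabicyclo[8.1.0]undec-6-ene core.
2. Enabling feature: C1–C10 is the bond shared by the oxirane (O, C1, C10) and the ten-membered carbocycle (C1–C10). It is also the α,β-bond of a glycidic carbonyl unit (C14=O on C10, oxygen on C1), which is a Darzens retron. Cutting it unravels both rings to an open-chain ω-formyl α-bromo-α-chloro ester.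
3. Forward: SmI2 converts C10(Br)(Cl) into a chloro-enolate. The aldol addition to the C1 aldehyde closes the cyclodecene first, and the C1 alkoxide then expels chloride and closes the oxirane second, in the same flask. Both C10 epimers of the precursor converge.
4. The open chain comes from C5–C6 (alkenyllithium + Weinreb amide), C7–C8 (Evans syn aldol, sets C7 and C8) and a 1,3-anti reduction (sets C6). The E-C4=C5 olefin with C15 comes from carboalumination of pent-4-yn-1-ol, and C8–C9–C10–C14 from tert-butyl 4-oxobutanoate.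

Key step: step 12

Remark on numbering: germacrane numbering of the target is used throughout. C1 is the oxirane CH, C10 the oxirane C bearing C14, C4=C5 the olefin with methyl C15 on C4, C6 and C8 the oxygenated carbons, and C7 the carbon bearing isopropyl.
Assumption: pent-4-yn-1-ol, (S)-4-benzyl-1,3-oxazolidin-2-one, 3-methylbutanoyl chloride and tert-butyl 4-oxobutanoate are taken as purchasable.

**Route**

Step 1
Reactants: 1 pent-4-yn-1-ol
Product: 3 (E)-5-iodo-4-methylpent-4-en-1-ol, via (E)-alkenyl(dimethyl)alane O-dimethylaluminium alkoxide 2 (not isolated)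
Conditions: Me3Al (3 equiv), Cp2ZrCl2 (0.25 equiv), CH2Cl2, 0 °C to rt; then I2, THF, −30 °C
Reagents that add atoms: trimethylaluminium C[Al](C)C; iodine II
Why: Negishi zirconium-catalysed carboalumination adds methyl and aluminium syn with aluminium at the terminus, and iodinolysis with retention fixes the E-trisubstituted C4=C5 olefin with C15 in place.

Step 2
Reactants: 3 (E)-5-iodo-4-methylpent-4-en-1-ol
Product: 4 (E)-triethyl[(5-iodo-4-methylpent-4-en-1-yl)oxy]silane
Conditions: TESCl, imidazole, CH2Cl2, 0 °C to rt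
Reagents that add atoms: chlorotriethylsilane CC[Si](Cl)(CC)CC
Why: Standard silylation masks the C1 hydroxyl for the lithiation, and a primary TES ether can later be oxidised directly to the aldehyde.

Step 3
Reactants: 5 (S)-4-benzyl-1,3-oxazolidin-2-one; 6 3-methylbutanoyl chloride
Product: 8 (S)-4-benzyl-3-(3-methylbutanoyl)-1,3-oxazolidin-2-one, via N-lithio oxazolidinone 7 (not isolated)
Conditions: n-BuLi, THF, −78 °C; then 6, −78 to 0 °C
Reagents that add atoms: none
Why: N-acylation of the lithiated Evans auxiliary installs C6, C7 and the isopropyl group.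

Step 4
Reactants: 8 (S)-4-benzyl-3-(3-methylbutanoyl)-1,3-oxazolidin-2-one; 9 tert-butyl 4-oxobutanoate
Product: 11 tert-butyl (4R,5S)-5-{[(4S)-4-benzyl-2-oxo-1,3-oxazolidin-3-yl]carbonyl}-4-hydroxy-6-methylheptanoate, via (Z)-dibutylboron enolate 10 (not isolated)
Conditions: Bu2BOTf, Et3N, CH2Cl2, −78 to 0 °C; then 9, −78 to 0 °C; H2O2, MeOH, pH 7 buffer
Reagents that add atoms: none
Why: In the Evans syn aldol the Z-boron enolate reacts through a Zimmerman–Traxler chair on the face away from the benzyl group, which should set C7 (S) and C8 (R) together.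

Step 5
Reactants: 11 syn aldol imide
Product: 12 tert-butyl (4R,5S)-4-hydroxy-5-[methoxy(methyl)carbamoyl]-6-methylheptanoate
Conditions: MeNH(OMe)·HCl, AlMe3, CH2Cl2, −20 to 0 °C; Rochelle salt
Reagents that add atoms: N,O-dimethylhydroxylamine hydrochloride CNOC.Cl
Why: The aluminium-amide Weinreb transamidation is directed to the imide carbonyl by the free C8 hydroxyl, and the bulky tert-butyl ester should neither react nor lactonise.

Step 6
Reactants: 12 hydroxy Weinreb amide; 4 alkenyl iodide
Product: 14 tert-butyl (4R,5S,7E)-4-hydroxy-8-methyl-6-oxo-5-(propan-2-yl)-11-(triethylsilyloxy)undec-7-enoate, via (E)-alkenyllithium 13 (not isolated)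
Conditions: 4 (2.5 equiv), t-BuLi (5 equiv), Et2O, −78 °C; then 12, THF, −78 to −40 °C; aq NH4Cl at −40 °C
Reagents that add atoms: none
Why: Iodine–lithium exchange proceeds with retention of olefin geometry, and the Weinreb ketone synthesis stops at the chelated tetrahedral adduct, while the tert-butyl ester is much slower towards the organolithium at this temperature.

Step 7
Reactants: 14 β-hydroxy enone
Product: 15 tert-butyl (4R,5S,6R,7E)-4,6-dihydroxy-8-methyl-5-(propan-2-yl)-11-(triethylsilyloxy)undec-7-enoate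
Conditions: Me4NBH(OAc)3, MeCN/AcOH 1:1, −30 °C
Reagents that add atoms: none
Why: In the Evans–Saksena reduction the C8 alkoxyborohydride delivers hydride intramolecularly through a chair, which should give the 1,3-anti diol and so set C6 (R).

Step 8
Reactants: 15 anti diol
Product: 16 tert-butyl (4R,5S,6R,7E)-8-methyl-5-(propan-2-yl)-4,6,11-tris(triethylsilyloxy)undec-7-enoate
Conditions: TESCl, imidazole, DMAP (cat.), DMF, rt
Reagents that add atoms: chlorotriethylsilane CC[Si](Cl)(CC)CC
Why: Silylation under non-Lewis-acidic conditions spares the tert-butyl ester and would also re-silylate any C1 hydroxyl freed by the acidic medium of step 7.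

Step 9
Reactants: 16 tris-TES ester
Product: 18 tert-butyl (2RS,4R,5S,6R,7E)-2-chloro-8-methyl-5-(propan-2-yl)-4,6,11-tris(triethylsilyloxy)undec-7-enoate, via lithium enolate 17 (not isolated)
Conditions: LDA, THF, −78 °C; cannulated into NCS, THF, −78 °C
Reagents that add atoms: N-chlorosuccinimide O=C1CCC(=O)N1Cl
Why: Electrophilic α-chlorination of the only enolisable position (C10) uses inverse addition to curb proton exchange, and the C10 epimer mixture is of no consequence.

Step 10
Reactants: 18 α-chloro ester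
Product: 20 tert-butyl (2RS,4R,5S,6R,7E)-2-bromo-2-chloro-8-methyl-5-(propan-2-yl)-4,6,11-tris(triethylsilyloxy)undec-7-enoate, via lithium chloro-enolate 19 (not isolated)
Conditions: LiHMDS, THF, −78 °C; NBS, −78 °C; aq Na2S2O3
Reagents that add atoms: N-bromosuccinimide O=C1CCC(=O)N1Br
Why: The more acidic α-chloro ester is enolised by the weaker amide base and brominated, which gives the geminal pair of one reductive trigger (Br) and one nucleofuge (Cl).

Step 11
Reactants: 20 α-bromo-α-chloro ester
Product: 21 tert-butyl (2RS,4R,5S,6R,7E)-2-bromo-2-chloro-8-methyl-11-oxo-5-(propan-2-yl)-4,6-bis(triethylsilyloxy)undec-7-enoate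
Conditions: (COCl)2, DMSO, CH2Cl2, −78 to −30 °C; Et3N, −78 to 0 °C
Reagents that add atoms: none
Why: Under Swern conditions the activated sulfonium species attacks only the unhindered primary TES ether oxygen, so C1 is desilylated and oxidised in one step while the secondary TES ethers stay.

Step 12
Reactants: 21 open-chain ω-formyl α-bromo-α-chloro ester
Product: 24 tert-butyl (1R,4E,6R,7S,8R,10S)-1,10-epoxy-6,8-bis(triethylsilyloxy)germacr-4-en-14-oate (cis-fused oxirane, C2 cis to C9), via samarium(III) chloro-enolate 22 (not isolated), via macrocyclic (1R,10R) samarium(III) chlorohydrin alkoxide 23 (not isolated)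
Conditions: SmI2 (2.3 equiv, 0.02 M), THF, −78 °C, 21 added by syringe pump (final 2 mM); dry air until colourless; KOt-Bu, −78 to 0 °C
Reagents that add atoms: none
Why: Proposed new method: two single-electron transfers from SmI2 cleave only the weaker C10–Br bond, so both C10 epimers of 21 collapse to one planar Sm(III) α-chloro ester enolate 22 whose site is fixed by the halogen and not by acidity, and the oxophilic Sm(III) then binds the C1 formyl oxygen and delivers C10 to C1 in a chelated Reformatsky-type aldol. The closest known reaction types are the SmI2-promoted intramolecular Reformatsky closure of medium and large rings and the stepwise reductive Darzens synthesis of glycidic esters from gem-dihalo esters (Reformatsky addition, then base), and what is new is their merger in a ten-membered carbocycle. The cyclodecene closes in a 10-(enolexo)-exo-trig aldol that forms C1–C10, and after Sm/K exchange the oxirane closes in a 3-exo-tet SN2 displacement of the tertiary chloride by O1 with inversion at C10. The C1/C10 relative configuration (C2 cis to C9 and trans to the ester) should follow from the antiperiplanar O1–C1–C10–Cl array required for closure, which a ring that already contains the E-C4=C5 olefin reaches with least strain in the cis-fused isomer, while mismatched potassium aldolates can revert by retro-aldol and be funnelled to the same product. The sense relative to C6–C8 (attack on the Si face of C1 giving 1R, and 10S after inversion) should be set by the tether, because A1,3 strain between C15 and C6–H and the outward OTES and isopropyl groups of the anti,syn C6–C8 triad leave one folded conformer in which the Sm-bound O1 lies on the ring periphery, on the ring face that bears the oxirane oxygen in the natural product. The step needs Br-over-Cl and halo-ester-over-aldehyde chemoselectivity and cyclisation over oligomerisation, which are secured by the Br/Cl pair, by −78 °C without HMPA or proton source, and by slow addition of 21 into excess SmI2 (fast second electron transfer, pseudo-high dilution, Sm template).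

Step 13
Reactants: 24 glycidic tert-butyl ester
Product: 25 (1R,4E,6R,7S,8R,10R)-1,10-epoxy-6,8-bis(triethylsilyloxy)germacr-4-en-14-ol (same spatial arrangement; the C10 descriptor changes by CIP rank only)
Conditions: DIBAL-H (3 equiv), CH2Cl2, −78 to −20 °C; Rochelle salt
Reagents that add atoms: none
Why: DIBAL-H reduces the ester to the primary alcohol at low temperature, where the oxirane and the silyl ethers are not touched.

Step 14
Reactants: 25 epoxy alcohol
Product: 26 (1R,4E,6R,7S,8R,10S)-1,10-epoxy-6,8-bis(triethylsilyloxy)germacr-4-en-14-al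
Conditions: Dess–Martin periodinane, CH2Cl2, 0 °C to rt
Reagents that add atoms: none
Why: Dess–Martin oxidation gives the α,β-epoxy aldehyde, which cannot epimerise because C10 carries no hydrogen.

Step 15
Reactants: 26 bis-TES epoxy aldehyde
Product: 27 (1R,4E,6R,7S,8R,10S)-1,10-epoxy-6,8-dihydroxygermacr-4-en-14-al
Conditions: HF·pyridine, pyridine, THF, 0 °C
Reagents that add atoms: none
Why: Buffered fluoride desilylation removes the labile TES ethers, the formyl group deactivates the oxirane towards acid, and C8–OH and C14 lie on opposite ring faces, so lactol formation would need a trans-bridged bicycle.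

Step 16
Reactants: 27 epoxy aldehyde diol
Product: 28 target
Conditions: Ac2O, pyridine, DMAP (cat.), CH2Cl2, 0 °C to rt
Reagents that add atoms: acetic anhydride CC(=O)OC(C)=O
Why: DMAP-catalysed acetylation esterifies both secondary hydroxyls without touching any stereocentre.

**Compound list**
1 | pent-4-yn-1-ol | C#CCCCO | starting material
2 | (E)-alkenyl(dimethyl)alane, O-dimethylaluminium alkoxide | C[Al](C)OCCC/C(C)=C/[Al](C)C | intermediate
3 | (E)-5-iodo-4-methylpent-4-en-1-ol | OCCC/C(C)=C/I | intermediate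
4 | (E)-triethyl[(5-iodo-4-methylpent-4-en-1-yl)oxy]silane | CC[Si](CC)(CC)OCCC/C(C)=C/I | intermediate
5 | (S)-4-benzyl-1,3-oxazolidin-2-one | O=C1N[C@@H](Cc2ccccc2)CO1 | starting material
6 | 3-methylbutanoyl chloride | CC(C)CC(=O)Cl | starting material
7 | N-lithio (S)-4-benzyl-1,3-oxazolidin-2-one | [Li]N1[C@@H](Cc2ccccc2)COC1=O | intermediate
8 | (S)-4-benzyl-3-(3-methylbutanoyl)-1,3-oxazolidin-2-one | CC(C)CC(=O)N1[C@@H](Cc2ccccc2)COC1=O | intermediate
9 | tert-butyl 4-oxobutanoate | O=CCCC(=O)OC(C)(C)C | starting material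
10 | (Z)-dibutylboron enolate of 8 | CCCCB(CCCC)O/C(=C\C(C)C)N1[C@@H](Cc2ccccc2)COC1=O | intermediate
11 | tert-butyl (4R,5S)-5-{[(4S)-4-benzyl-2-oxo-1,3-oxazolidin-3-yl]carbonyl}-4-hydroxy-6-methylheptanoate | O=C1OC[C@H](Cc2ccccc2)N1C(=O)[C@@H](C(C)C)[C@H](O)CCC(=O)OC(C)(C)C | intermediate
12 | tert-butyl (4R,5S)-4-hydroxy-5-[methoxy(methyl)carbamoyl]-6-methylheptanoate | CON(C)C(=O)[C@@H](C(C)C)[C@H](O)CCC(=O)OC(C)(C)C | intermediate
13 | (E)-[2-methyl-5-(triethylsilyloxy)pent-1-en-1-yl]lithium | CC[Si](CC)(CC)OCCC/C(C)=C/[Li] | intermediate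
14 | tert-butyl (4R,5S,7E)-4-hydroxy-8-methyl-6-oxo-5-(propan-2-yl)-11-(triethylsilyloxy)undec-7-enoate | CC[Si](CC)(CC)OCCC/C(C)=C/C(=O)[C@@H](C(C)C)[C@H](O)CCC(=O)OC(C)(C)C | intermediate
15 | tert-butyl (4R,5S,6R,7E)-4,6-dihydroxy-8-methyl-5-(propan-2-yl)-11-(triethylsilyloxy)undec-7-enoate | CC[Si](CC)(CC)OCCC/C(C)=C/[C@@H](O)[C@@H](C(C)C)[C@H](O)CCC(=O)OC(C)(C)C | intermediate
16 | tert-butyl (4R,5S,6R,7E)-8-methyl-5-(propan-2-yl)-4,6,11-tris(triethylsilyloxy)undec-7-enoate | CC[Si](CC)(CC)OCCC/C(C)=C/[C@@H](O[Si](CC)(CC)CC)[C@@H](C(C)C)[C@H](O[Si](CC)(CC)CC)CCC(=O)OC(C)(C)C | intermediate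
17 | lithium enolate of 16 | CC[Si](CC)(CC)OCCC/C(C)=C/[C@@H](O[Si](CC)(CC)CC)[C@@H](C(C)C)[C@H](O[Si](CC)(CC)CC)CC=C(O[Li])OC(C)(C)C | intermediate
18 | tert-butyl (2RS,4R,5S,6R,7E)-2-chloro-8-methyl-5-(propan-2-yl)-4,6,11-tris(triethylsilyloxy)undec-7-enoate | CC[Si](CC)(CC)OCCC/C(C)=C/[C@@H](O[Si](CC)(CC)CC)[C@@H](C(C)C)[C@H](O[Si](CC)(CC)CC)CC(Cl)C(=O)OC(C)(C)C | intermediate
19 | lithium enolate of 18 | CC[Si](CC)(CC)OCCC/C(C)=C/[C@@H](O[Si](CC)(CC)CC)[C@@H](C(C)C)[C@H](O[Si](CC)(CC)CC)CC(Cl)=C(O[Li])OC(C)(C)C | intermediate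
20 | tert-butyl (2RS,4R,5S,6R,7E)-2-bromo-2-chloro-8-methyl-5-(propan-2-yl)-4,6,11-tris(triethylsilyloxy)undec-7-enoate | CC[Si](CC)(CC)OCCC/C(C)=C/[C@@H](O[Si](CC)(CC)CC)[C@@H](C(C)C)[C@H](O[Si](CC)(CC)CC)CC(Cl)(Br)C(=O)OC(C)(C)C | intermediate
21 | tert-butyl (2RS,4R,5S,6R,7E)-2-bromo-2-chloro-8-methyl-11-oxo-5-(propan-2-yl)-4,6-bis(triethylsilyloxy)undec-7-enoate | O=CCC/C(C)=C/[C@@H](O[Si](CC)(CC)CC)[C@@H](C(C)C)[C@H](O[Si](CC)(CC)CC)CC(Cl)(Br)C(=O)OC(C)(C)C | intermediate
22 | samarium(III) α-chloro ester enolate of the open chain | O=CCC/C(C)=C/[C@@H](O[Si](CC)(CC)CC)[C@@H](C(C)C)[C@H](O[Si](CC)(CC)CC)CC(Cl)=C(O[Sm](I)I)OC(C)(C)C | intermediate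
23 | (1R,10R) ten-membered chlorohydrin as its samarium(III) alkoxide | CC[Si](CC)(CC)O[C@@H]1/C=C(\C)CC[C@@H](O[Sm](I)I)[C@@](Cl)(C(=O)OC(C)(C)C)C[C@@H](O[Si](CC)(CC)CC)[C@@H]1C(C)C | intermediate
24 | tert-butyl (1R,4E,6R,7S,8R,10S)-1,10-epoxy-6,8-bis(triethylsilyloxy)germacr-4-en-14-oate | CC[Si](CC)(CC)O[C@@H]1/C=C(\C)CC[C@H]2O[C@@]2(C(=O)OC(C)(C)C)C[C@@H](O[Si](CC)(CC)CC)[C@@H]1C(C)C | intermediate
25 | (1R,4E,6R,7S,8R,10R)-1,10-epoxy-6,8-bis(triethylsilyloxy)germacr-4-en-14-ol | CC[Si](CC)(CC)O[C@@H]1/C=C(\C)CC[C@H]2O[C@@]2(CO)C[C@@H](O[Si](CC)(CC)CC)[C@@H]1C(C)C | intermediate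
26 | (1R,4E,6R,7S,8R,10S)-1,10-epoxy-6,8-bis(triethylsilyloxy)germacr-4-en-14-al | CC[Si](CC)(CC)O[C@@H]1/C=C(\C)CC[C@H]2O[C@@]2(C=O)C[C@@H](O[Si](CC)(CC)CC)[C@@H]1C(C)C | intermediate
27 | (1R,4E,6R,7S,8R,10S)-1,10-epoxy-6,8-dihydroxygermacr-4-en-14-al | O[C@@H]1/C=C(\C)CC[C@H]2O[C@@]2(C=O)C[C@@H](O)[C@@H]1C(C)C | intermediate
28 | (1R,4E,6R,7S,8R,10S)-6,8-diacetoxy-1,10-epoxygermacr-4-en-14-al | CC(=O)O[C@@H]1/C=C(\C)CC[C@H]2O[C@@]2(C=O)C[C@@H](OC(C)=O)[C@@H]1C(C)C | target

**Step count**
Total step count: 16. Longest linear sequence: 14 (steps 3 to 16). Steps 1 and 2 form the short branch that joins at step 6.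

**Steps most likely to fail**

*First, step 12.*
- The samarium enolate may be protonated or may oligomerise before the ten-membered ring closes.
- The remaining C–Cl bond may be reduced, with β-elimination following.
- The tether may give poor facial selectivity, or a trans-fused closure.
- The fallback uses known chemistry. It separates ring closure from oxygen delivery and puts the oxirane configuration under reagent control. It sets out from 16 and returns at 25.
- The enolate of 16 (LDA, THF, −78 °C) is trapped with ClP(OEt)2 and oxidised with H2O2 to the α-phosphono ester F1.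
- Swern oxidation of the primary TES ether gives the phosphono aldehyde F2.
- An intramolecular Horner–Wadsworth–Emmons reaction under Masamune–Roush conditions (LiCl, DBU, MeCN, high dilution) should give the macrocyclic 1(10)E enoate F3, in which C2 is trans to the ester and so cis to C9.
- DIBAL-H gives the allylic alcohol F4.
- Sharpless asymmetric epoxidation (Ti(OiPr)4, D-(−)-DET, TBHP, 4 Å sieves, CH2Cl2, −20 °C) should deliver oxygen to the face that gives the (R,R)-type epoxy alcohol 25.

*Second, step 6.*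
- The hindered α-isopropyl Weinreb amide may react slowly.
- Attack of the organolithium on the tert-butyl ester, or lactonisation of the C8 alkoxide, may then compete.
- The fallback replaces the polar addition by a neutral palladium-catalysed acyl coupling. It sets out from 11 and returns at 14.
- Lithium ethanethiolate (EtSH, n-BuLi, THF, 0 °C) converts 11 into the S-ethyl thioester F5.
- Alkenyllithium 13 is transmetalated with ZnBr2 to the alkenylzinc bromide F6.
- A Fukuyama coupling of F5 with F6 (PdCl2(dppf) cat., THF/toluene, rt) should give 14 directly.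

*Third, step 15.*
- Once the hydroxyls are free next to the formyl oxirane, transannular hemiacetal formation or acid-induced opening of the oxirane may erode the material.
- The fallback reveals the aldehyde last, with the acetates already in place. It sets out from 25 and returns at 28.
- The primary alcohol of 25 is capped (TBDPSCl, imidazole, CH2Cl2) to give the TBDPS ether F7.
- The two TES ethers are removed selectively (AcOH/THF/H2O, rt) to give the diol F8.
- Acetylation (Ac2O, pyridine, DMAP) gives the diacetate F9.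
- Buffered fluoride (TBAF/AcOH, THF) frees the primary alcohol F10.
- Dess–Martin oxidation gives 28.

**Further compounds**
F1 | step 12 | tert-butyl (2RS,4R,5S,6R,7E)-2-(diethoxyphosphoryl)-8-methyl-5-(propan-2-yl)-4,6,11-tris(triethylsilyloxy)undec-7-enoate | CC[Si](CC)(CC)OCCC/C(C)=C/[C@@H](O[Si](CC)(CC)CC)[C@@H](C(C)C)[C@H](O[Si](CC)(CC)CC)CC(P(=O)(OCC)OCC)C(=O)OC(C)(C)C
F2 | step 12 | tert-butyl (2RS,4R,5S,6R,7E)-2-(diethoxyphosphoryl)-8-methyl-11-oxo-5-(propan-2-yl)-4,6-bis(triethylsilyloxy)undec-7-enoate | O=CCC/C(C)=C/[C@@H](O[Si](CC)(CC)CC)[C@@H](C(C)C)[C@H](O[Si](CC)(CC)CC)CC(P(=O)(OCC)OCC)C(=O)OC(C)(C)C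
F3 | step 12 | tert-butyl (1(10)E,4E,6R,7S,8R)-6,8-bis(triethylsilyloxy)germacra-1(10),4-dien-14-oate | CC[Si](CC)(CC)O[C@@H]1/C=C(\C)CC/C=C(/C(=O)OC(C)(C)C)C[C@@H](O[Si](CC)(CC)CC)[C@@H]1C(C)C
F4 | step 12 | (1(10)E,4E,6R,7S,8R)-6,8-bis(triethylsilyloxy)germacra-1(10),4-dien-14-ol | CC[Si](CC)(CC)O[C@@H]1/C=C(\C)CC/C=C(/CO)C[C@@H](O[Si](CC)(CC)CC)[C@@H]1C(C)C
F5 | step 6 | tert-butyl (4R,5S)-5-[(ethylsulfanyl)carbonyl]-4-hydroxy-6-methylheptanoate | CCSC(=O)[C@@H](C(C)C)[C@H](O)CCC(=O)OC(C)(C)C
F6 | step 6 | (E)-[2-methyl-5-(triethylsilyloxy)pent-1-en-1-yl]zinc bromide | CC[Si](CC)(CC)OCCC/C(C)=C/[Zn]Br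
F7 | step 15 | (1R,4E,6R,7S,8R,10R)-14-(tert-butyldiphenylsilyloxy)-1,10-epoxy-6,8-bis(triethylsilyloxy)germacr-4-ene | CC[Si](CC)(CC)O[C@@H]1/C=C(\C)CC[C@H]2O[C@@]2(CO[Si](c3ccccc3)(c4ccccc4)C(C)(C)C)C[C@@H](O[Si](CC)(CC)CC)[C@@H]1C(C)C
F8 | step 15 | (1R,4E,6R,7S,8R,10R)-14-(tert-butyldiphenylsilyloxy)-1,10-epoxygermacr-4-ene-6,8-diol | O[C@@H]1/C=C(\C)CC[C@H]2O[C@@]2(CO[Si](c3ccccc3)(c4ccccc4)C(C)(C)C)C[C@@H](O)[C@@H]1C(C)C
F9 | step 15 | (1R,4E,6R,7S,8R,10R)-14-(tert-butyldiphenylsilyloxy)-1,10-epoxygermacr-4-ene-6,8-diyl diacetate | CC(=O)O[C@@H]1/C=C(\C)CC[C@H]2O[C@@]2(CO[Si](c3ccccc3)(c4ccccc4)C(C)(C)C)C[C@@H](OC(C)=O)[C@@H]1C(C)C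
F10 | step 15 | (1R,4E,6R,7S,8R,10R)-1,10-epoxy-14-hydroxygermacr-4-ene-6,8-diyl diacetate | CC(=O)O[C@@H]1/C=C(\C)CC[C@H]2O[C@@]2(CO)C[C@@H](OC(C)=O)[C@@H]1C(C)C
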